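The closed flask blue has two tank neighbours here, teal and green, and I reckon target in each before I look.

    intermediate C → target (k1 = 0.010 min⁻¹)
    intermediate B → side product (k2 = 0.047 min⁻¹)
    target → over-reaction product (k3 = 3.1 × 10⁻⁵ min⁻¹)
    starting material → intermediate A (k4 = 0.070 min⁻¹)
    intermediate B → intermediate C (k5 = 0.038 min⁻¹)
    intermediate A → intermediate B (k6 = 0.041 min⁻¹)

in all of them: starting material 1.0 M
- blue: time 2.5 h; a closed flask charged with all of it at once and left for 2.5 h
- teal: a single well-mixed tank run continuously and read at steady state, 2.5 h in it on average
- green: one stirred flow tank at steady state, fed with the mixture as stated, mean residence time 12.5 h

1. the set-up with the highest amount of target at the outlet or at the end, in percent of the starting material put in ("none" if the first two lie within 2 percentage points) (blue / teal / green / none)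
2. amount of target at the outlet or at the end, in percent of the starting material put in, blue
3. amount of target at the outlet or at the end, in percent of the starting material put in, teal
4. amount of target at the outlet or at the end, in percent of the starting material put in, green

**Branch share.** Intermediate B leaves by two first-order steps, 0.038 min⁻¹ towards intermediate C and 0.047 min⁻¹ towards side product. I call φ the constant towards intermediate C over the sum of the two, the selectivity of the branch: φ = 44.7%. The ratio holds at each moment and in each vessel, so intermediate C receives φ of whatever intermediate B reacts.

**First way.** Let a stage's mean life be one over its total constant. The step intermediate C → target is the rate-limiting step, with 100 min, longer than any other stage's. The stages sum to L = 150 min. I treat a tank of mean residence time τ as one lumped step, so target is φ times τ over τ plus L. That gives 22.3% in teal and 37.2% in green.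

**Second way.** In a tank each stage is its own balance and passes on kτ over one plus kτ, where k is its total constant. Target then loses a factor one plus τ times 3.1 × 10⁻⁵ min⁻¹. Multiplying these with φ gives 19.4% in teal and 36.1% in green.

**Which cheats.** The lump does. Written over a common denominator, the product has one plus L/τ plus further positive terms below φ, and the lump drops those terms, so in teal it reads higher. I keep the product.

**Closed flask.** In blue I count the first stages as a lag of 50.4 min, and I let the step intermediate C → target run for the rest of the time. That gives 28.2%. My pick, with the product for the tanks, is green.

**The result.** The forecast gives 27.4%, 19.4% and 36.1% for blue, teal and green, picks green, and says “teal trails blue at equal time because of back-mixing”. The simulation gives 27.4%, 19.4% and 36.1%, and green is best.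

**What ran when.** In blue the early steps ran first, starting material having a half-life of 0.17 h by its own step, and after 2.5 h intermediate C still stood at 16.9% of the charge. In green, intermediate B stands at 1.47% and intermediate C at 4.92% of the charge, and target reaches 80.8% of φ. The teal tank at ten times its residence time reads 38.7% target, 6 percentage points below φ.

All constants were drawn at random within sensible limits; the run is a simulation.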